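**Retrosynthetic overview**

Locants used below: lactone C1(=O)–C2H2–C3H(OO)–C4(Me)(O)–C5H2–C6(Me)(OO)–C7H2–C8H(Me)–side chain.
- The 1,2-dioxane ring is closed last: C3–O by oxa-Michael addition of a C6 hydroperoxide onto a preformed butenolide; C6–OO by Co-catalysed hydroperoxysilylation of a C6=CH2 alkene made from a C6 ketone.
- Key C4–C5 bond: the γ-carbon of α-angelica lactone (butenolide ring bought intact) attacks the α-carbon of the C6 ketone, made electrophilic as an azoalkene (enolonium equivalent); this sets C4.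
- The α-chloroketone comes from a β-methyl ester and LiCH2Cl; the ester (C8) from Cu-catalysed asymmetric conjugate addition of the side-chain Grignard reagent to methyl crotonate.
- The side-chain chloride comes from 5-chloropent-1-yne by carboalumination and benzylation (E-alkene). Ring order: butenolide (purchased), then 1,2-dioxane.

Assumption: in step 5 the catalyst antipode named is the one taken to give the drawn configuration; the mirror-image (pseudo-enantiomeric) catalyst is equally available and is used if the sense proves opposite. The ligand in step 2 is available in both forms, and its enantiomer is chosen so that the drawn configuration is formed.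

**Route**

Step 1
Reactants: 1 5-chloropent-1-yne; 2 benzyl chloride
Product: 4 [(2E)-6-chloro-3-methylhex-2-en-1-yl]benzene, via alkenylalane 3 (not isolated)
Conditions: AlMe3 (2 equiv), Cp2ZrCl2 (0.25 equiv), CH2Cl2, 0 °C to rt; then 2, Pd(PPh3)4 (3 mol %), THF, rt; aq. HCl
Reagents that add atoms: trimethylaluminium, C[Al](C)C
Why: Negishi Zr-catalysed syn-carboalumination puts Me and Al cis on the terminal alkyne, and Pd-catalysed cross-coupling of the alkenylalane with the benzylic chloride goes with retention, fixing the E trisubstituted alkene while the primary alkyl chloride stays inert.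

Step 2
Reactants: 4 [(2E)-6-chloro-3-methylhex-2-en-1-yl]benzene; 5 methyl (E)-but-2-enoate (methyl crotonate)
Product: 7 methyl (3S,7E)-3,7-dimethyl-9-phenylnon-7-enoate, via Grignard reagent 6 (not isolated)
Conditions: Mg (I2), Et2O, reflux; then MgBr2·OEt2 (1 equiv), 5, CuI (2 mol %), Tol-BINAP (3 mol %, whichever enantiomer leads to the 3S ester), t-BuOMe, −40 °C; 1 M HCl
Reagents that add atoms: none
Why: Cu-catalysed asymmetric conjugate addition of a Grignard reagent to an enoate (Feringa–Loh conditions), in which the chiral bisphosphine–copper complex selects the enoate face and sets C8 as S.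

Step 3
Reactants: 7 methyl (3S,7E)-3,7-dimethyl-9-phenylnon-7-enoate
Product: 8 (4S,8E)-1-chloro-4,8-dimethyl-10-phenyldec-8-en-2-one
Conditions: ICH2Cl (1.5 equiv), MeLi·LiBr (1.5 equiv), THF/Et2O, −78 °C; AcOH quench at −78 °C
Reagents that add atoms: chloroiodomethane, ClCI
Why: Carbenoid homologation of an ester: chloromethyllithium formed in situ adds once, and the tetrahedral lithium alkoxide survives at −78 °C until the cold acidic quench releases the chloromethyl ketone; C8 is not touched.

Step 4
Reactants: 8 (4S,8E)-1-chloro-4,8-dimethyl-10-phenyldec-8-en-2-one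
Product: 9 tert-butyl 2-[(4S,8E)-1-chloro-4,8-dimethyl-10-phenyldec-8-en-2-ylidene]hydrazine-1-carboxylate (E/Z about C=N)
Conditions: BocNHNH2 (1.05 equiv), MgSO4, Et2O, 0 °C to rt
Reagents that add atoms: tert-butyl carbazate, CC(C)(C)OC(=O)NN
Why: Hydrazone condensation at the ketone is faster than displacement of chloride at 0 °C and gives the stable α-chloro N-Boc hydrazone, the azoalkene precursor.

Step 5
Reactants: 9 tert-butyl 2-[(4S,8E)-1-chloro-4,8-dimethyl-10-phenyldec-8-en-2-ylidene]hydrazine-1-carboxylate; 10 α-angelica lactone (5-methylfuran-2(3H)-one)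
Product: 13 (5R)-5-[(4S,8E)-4,8-dimethyl-2-oxo-10-phenyldec-8-en-1-yl]-5-methylfuran-2(5H)-one, via azoalkene 11 (not isolated), via hydrazone adduct 12 (not isolated)
Conditions: 10 (1.5 equiv), Na2CO3 (2 equiv), 9-amino-9-deoxy-epi-quinidine 3,5-(CF3)2C6H3 squaramide (10 mol %), toluene, −20 °C; then OHC–CO2H (50 % aq., 5 equiv), THF, rt
Reagents that add atoms: water, O
Why: Proposed new method: carbonate removes HCl from 9 to give azoalkene 11, a soft Michael acceptor whose terminal CH2 is the ketone α-carbon made electrophilic (enolonium equivalent, as in Coltart-type reversed-polarity α-alkylation of ketones via azoalkenes); the bifunctional squaramide holds the dienolate of 10 as a quinuclidinium ion pair and hydrogen-bonds the N=N–C=O unit, so the γ-carbon adds to one face and sets C4 as R, by analogy with squaramide- and thiourea-catalysed direct vinylogous Michael additions of α-angelica lactone to nitroalkenes; the hydrazone keeps the ketone masked during the basic stage, and acidic exchange with glyoxylic acid then frees it.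

Step 6
Reactants: 13 (5R)-5-[(4S,8E)-4,8-dimethyl-2-oxo-10-phenyldec-8-en-1-yl]-5-methylfuran-2(5H)-one
Product: 14 (5R)-5-[(4S,8E)-4,8-dimethyl-2-methylidene-10-phenyldec-8-en-1-yl]-5-methylfuran-2(5H)-one
Conditions: Zn, CH2Br2, TiCl4 (Takai–Lombardo reagent), THF/CH2Cl2, 0 °C to rt
Reagents that add atoms: dibromomethane, BrCBr
Why: Takai–Lombardo methylenation is non-basic and attacks ketones but not lactones, so the β-acyloxy ketone neither eliminates nor cyclises onto the butenolide, and no stereocentre is affected.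

Step 7
Reactants: 14 (5R)-5-[(4S,8E)-4,8-dimethyl-2-methylidene-10-phenyldec-8-en-1-yl]-5-methylfuran-2(5H)-one
Product: 15 (5R)-5-methyl-5-[(4S,8E)-2,4,8-trimethyl-10-phenyl-2-(triethylsilylperoxy)dec-8-en-1-yl]furan-2(5H)-one (both C6 epimers, about 1:1)
Conditions: O2 (1 atm), Et3SiH (2 equiv), Co(acac)2 (5 mol %), ClCH2CH2Cl, rt
Reagents that add atoms: dioxygen, O=O; triethylsilane, CC[SiH](CC)CC
Why: Mukaiyama–Isayama hydroperoxysilylation: the cobalt hydride transfers H to the least hindered, electron-rich 1,1-disubstituted alkene in preference to the trisubstituted and the electron-poor butenolide alkenes, and the tertiary C6 radical is trapped by O2 and silylated; C6 forms without facial control, so both epimers are carried on.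

Step 8
Reactants: 15 (5R)-5-methyl-5-[(4S,8E)-2,4,8-trimethyl-10-phenyl-2-(triethylsilylperoxy)dec-8-en-1-yl]furan-2(5H)-one
Product: 17 plakortolide G, via hydroperoxide 16 (not isolated)
Conditions: HCl (cat.), MeOH, 0 °C; then Et2NH (cat.), CF3CH2OH, rt; chromatography
Reagents that add atoms: none
Why: Acid methanolysis frees the tertiary hydroperoxide, which closes by amine-catalysed 6-exo intramolecular oxa-Michael addition from the butenolide face that carries the C5 tether, so C3 is set cis to C4 (cis-fused peroxylactone); the 6R product is separated from its C6 epimer by chromatography.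

**Compound list**

1 | 5-chloropent-1-yne | C#CCCCCl | starting material
2 | benzyl chloride | ClCc1ccccc1 | starting material
3 | (E)-(5-chloro-2-methylpent-1-en-1-yl)dimethylalumane | C/C(=C\[Al](C)C)CCCCl | intermediate
4 | [(2E)-6-chloro-3-methylhex-2-en-1-yl]benzene | C/C(=C\Cc1ccccc1)CCCCl | intermediate
5 | methyl (E)-but-2-enoate (methyl crotonate) | C/C=C/C(=O)OC | starting material
6 | [(4E)-4-methyl-6-phenylhex-4-en-1-yl]magnesium chloride | C/C(=C\Cc1ccccc1)CCC[Mg]Cl | intermediate
7 | methyl (3S,7E)-3,7-dimethyl-9-phenylnon-7-enoate | C/C(=C\Cc1ccccc1)CCC[C@H](C)CC(=O)OC | intermediate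
8 | (4S,8E)-1-chloro-4,8-dimethyl-10-phenyldec-8-en-2-one | C/C(=C\Cc1ccccc1)CCC[C@H](C)CC(=O)CCl | intermediate
9 | tert-butyl 2-[(4S,8E)-1-chloro-4,8-dimethyl-10-phenyldec-8-en-2-ylidene]hydrazine-1-carboxylate (E/Z about C=N) | C/C(=C\Cc1ccccc1)CCC[C@H](C)CC(CCl)=NNC(=O)OC(C)(C)C | intermediate
10 | α-angelica lactone (5-methylfuran-2(3H)-one) | CC1=CCC(=O)O1 | starting material
11 | tert-butyl (E)-2-[(4S,8E)-4,8-dimethyl-10-phenyldeca-1,8-dien-2-yl]diazene-1-carboxylate | C/C(=C\Cc1ccccc1)CCC[C@H](C)CC(=C)/N=N/C(=O)OC(C)(C)C | intermediate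
12 | tert-butyl 2-{(4S,8E)-4,8-dimethyl-1-[(2R)-2-methyl-5-oxo-2,5-dihydrofuran-2-yl]-10-phenyldec-8-en-2-ylidene}hydrazine-1-carboxylate | C/C(=C\Cc1ccccc1)CCC[C@H](C)CC(C[C@@]1(C)OC(=O)C=C1)=NNC(=O)OC(C)(C)C | intermediate
13 | (5R)-5-[(4S,8E)-4,8-dimethyl-2-oxo-10-phenyldec-8-en-1-yl]-5-methylfuran-2(5H)-one | C/C(=C\Cc1ccccc1)CCC[C@H](C)CC(=O)C[C@@]1(C)OC(=O)C=C1 | intermediate
14 | (5R)-5-[(4S,8E)-4,8-dimethyl-2-methylidene-10-phenyldec-8-en-1-yl]-5-methylfuran-2(5H)-one | C/C(=C\Cc1ccccc1)CCC[C@H](C)CC(=C)C[C@@]1(C)OC(=O)C=C1 | intermediate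
15 | (5R)-5-methyl-5-[(4S,8E)-2,4,8-trimethyl-10-phenyl-2-(triethylsilylperoxy)dec-8-en-1-yl]furan-2(5H)-one, both epimers at the peroxide carbon | C/C(=C\Cc1ccccc1)CCC[C@H](C)CC(C)(OO[Si](CC)(CC)CC)C[C@@]1(C)OC(=O)C=C1 | intermediate
16 | (5R)-5-[(4S,8E)-2-hydroperoxy-2,4,8-trimethyl-10-phenyldec-8-en-1-yl]-5-methylfuran-2(5H)-one, both epimers at the peroxide carbon | C/C(=C\Cc1ccccc1)CCC[C@H](C)CC(C)(OO)C[C@@]1(C)OC(=O)C=C1 | intermediate
17 | plakortolide G, (3R,4aR,7aR)-3-[(2S,6E)-2,6-dimethyl-8-phenyloct-6-en-1-yl]-3,4a-dimethyltetrahydro-3H-furo[3,2-c][1,2]dioxin-6(4H)-one | C/C(=C\Cc1ccccc1)CCC[C@H](C)C[C@]1(C)C[C@@]2(C)OC(=O)C[C@H]2OO1 | target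

**Step count and risks**

Total steps: 8. Longest linear sequence: 8 (from 1; 2, 5 and 10 are purchased).

The three steps most likely to fail:

Step 5 (key coupling). The pairing of α-angelica lactone with an azoalkene is untested. The risks are attack through the α-carbon of the lactone, closure of the hydrazone nitrogen onto the new butenolide (formal [4+2] adduct) and low enantioselectivity. The fallback sets out from 8 and comes back at 14, bypassing 13. Ketone 8 is methylenated with Cp2Ti(μ-Cl)(μ-CH2)AlMe2 to the allyl chloride F1. The lithium enolate of commercial (2S,5S)-2-tert-butyl-5-methyl-1,3-dioxolan-4-one (LiN(i-Pr)2, THF, −78 °C, NaI) is alkylated anti to the tert-butyl group (Seebach self-regeneration of stereocentres) to give the dioxolanone F2 with C4 already R. Reduction with i-Bu2AlH at −78 °C gives the lactol F3. A Z-selective Horner–Wadsworth–Emmons reaction with ethyl (diphenoxyphosphoryl)acetate and NaH opens the lactol with loss of pivalaldehyde to the hydroxy Z-enoate F4, which lactonises on work-up to 14.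

Step 7 (hydroperoxysilylation). Cobalt hydride may also attack the side-chain trisubstituted alkene or the butenolide, and C6 forms as a 1:1 mixture, halving the yield. The fallback sets out from 14 and comes back at 17, replacing radical hydrogen-atom transfer by electrophilic peroxymercuration. Hg(OAc)2 and anhydrous H2O2 in Et2O/CH2Cl2 add in the Markovnikov sense across the less hindered 1,1-disubstituted alkene to give the mercurated hydroperoxide F5. Et2NH in CF3CH2OH closes the dioxane to the organomercurial peroxylactone F6. NaBH4 in aqueous NaOH at 0 °C removes mercury to give 17, again separated from its C6 epimer.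

Step 3 (chloromethyl ketone). A second addition of the carbenoid to the ketone, giving chlorohydrin or epoxide, is the main danger with a simple methyl ester. The fallback sets out from 7 and comes back at 8. Dimethylsulfoxonium methylide (Me3S(O)I, KOt-Bu, THF, reflux) is acylated by 7 to give the β-keto sulfoxonium ylide F7, which cannot over-add. Anhydrous HCl in THF at 65 °C then displaces dimethyl sulfoxide to return 8.

**Further compounds**

F1 | step 5 | [(2E,7S)-9-(chloromethyl)-3,7-dimethyldeca-2,9-dien-1-yl]benzene | C/C(=C\Cc1ccccc1)CCC[C@H](C)CC(=C)CCl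
F2 | step 5 | (2S,5R)-2-tert-butyl-5-[(4S,8E)-4,8-dimethyl-2-methylidene-10-phenyldec-8-en-1-yl]-5-methyl-1,3-dioxolan-4-one | C/C(=C\Cc1ccccc1)CCC[C@H](C)CC(=C)C[C@@]1(C)O[C@H](C(C)(C)C)OC1=O
F3 | step 5 | (2S,5R)-2-tert-butyl-5-[(4S,8E)-4,8-dimethyl-2-methylidene-10-phenyldec-8-en-1-yl]-5-methyl-1,3-dioxolan-4-ol (anomer mixture) | C/C(=C\Cc1ccccc1)CCC[C@H](C)CC(=C)C[C@@]1(C)O[C@H](C(C)(C)C)OC1O
F4 | step 5 | ethyl (2Z,4R,8S,12E)-4-hydroxy-4,8,12-trimethyl-6-methylidene-14-phenyltetradeca-2,12-dienoate | C/C(=C\Cc1ccccc1)CCC[C@H](C)CC(=C)C[C@@](C)(O)/C=C\C(=O)OCC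
F5 | step 7 | (5R)-5-[(4S,8E)-2-[(acetoxymercurio)methyl]-2-hydroperoxy-4,8-dimethyl-10-phenyldec-8-en-1-yl]-5-methylfuran-2(5H)-one, both epimers at the peroxide carbon | C/C(=C\Cc1ccccc1)CCC[C@H](C)CC(C[Hg]OC(C)=O)(OO)C[C@@]1(C)OC(=O)C=C1
F6 | step 7 | (4aR,7aR)-3-[(acetoxymercurio)methyl]-3-[(2S,6E)-2,6-dimethyl-8-phenyloct-6-en-1-yl]-4a-methyltetrahydro-3H-furo[3,2-c][1,2]dioxin-6(4H)-one, both epimers at C3 | C/C(=C\Cc1ccccc1)CCC[C@H](C)CC1(C[Hg]OC(C)=O)C[C@@]2(C)OC(=O)C[C@H]2OO1
F7 | step 3 | (4S,8E)-1-[dimethyl(oxo)-λ6-sulfanylidene]-4,8-dimethyl-10-phenyldec-8-en-2-one | C/C(=C\Cc1ccccc1)CCC[C@H](C)CC(=O)C=S(C)(C)=O
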